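The constants used here are invented; the run is a simulation.

Which of the four flasks holds the most target after 25 min, and how much, when solid substrate enters the solution slowly and must then pass through a chain of steps?

    solid substrate ⇌ starting material, rate k1*(cs1 - [starting material]) while solid is left; crystals form when [starting material] > cs1 (cs1 = 1.2 M, k1 = 4.3 × 10⁻⁴ s⁻¹)
    intermediate B → target (k2 = 3.3 × 10⁻⁴ s⁻¹, Ea2 = 100 kJ mol⁻¹)
    intermediate A → intermediate B (k3 = 0.0010 s⁻¹, Ea3 = 108 kJ mol⁻¹)
    starting material + target → side product (k4 = 6.2 × 10⁻⁴ M⁻¹ s⁻¹, Ea4 = 64.0 kJ mol⁻¹)
    starting material → intermediate A (k5 = 6.1 × 10⁻⁴ s⁻¹, Ea5 = 111 kJ mol⁻¹)
    (constants at 70 °C)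

| setting | Tuesday's | Wednesday's | Thursday's | Saturday's |
|---|---|---|---|---|
| solid substrate | 1.2 M | 1.2 M | 1.2 M | 1.2 M |
| temperature | 20 °C | 45 °C | 95 °C | 70 °C |
| time | 25 min | 25 min | 25 min | 25 min |

- in percentages every species weighs as the solid substrate in it: one side product counts as two
- as a solid, counted per litre of solution: solid substrate
- the list of constants is for 70 °C, to be carried to other temperatures by the activation energies
- at the start none of the solid substrate is in solution
- what has only dissolved of solid substrate counts as not reacted

1. which flask leads in amount of target, in percent of the solid substrate charged ("all alike" within 1.5 percentage points) (Tuesday's / Wednesday's / Thursday's / Saturday's / all alike)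
2. how much target is there at the end, in percent of the solid substrate charged: Tuesday's
3. how much target is there at the end, in percent of the solid substrate charged: Wednesday's
4. how much target is there at the end, in percent of the solid substrate charged: Thursday's
5. how much target is there at the end, in percent of the solid substrate charged: Saturday's

I reckoned Thursday's flask first, in fractions of the charge. I carried the constants to 95 °C and took one over each constant as that step's mean time:

starting material 1.95 min, intermediate A 1.27 min, intermediate B 4.67 min; sum 7.89 min

That sum is shorter than the run, so I treated Thursday's chain as a steady stream. I took starting material to level off where dissolution equals its step to intermediate A, and I reckoned the feed from that level: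

plateau of starting material 4.78%
feed 0.0246 min⁻¹
fed during the run 61.4%

The feed times the summed mean times is a rate divided by rates, so time drops out. I call this the hold-up: the share of the charge standing in the chain as starting material and the two intermediates while solid still feeds it.

hold-up 19.4%
target, fed minus hold-up 42.0%

At Saturday's 70 °C, with the feed at its top rate, the hold-up is 244%, against 64.5% fed. The subtraction goes negative there, so this reckoning gave no target figure for Saturday's flask. Wednesday's gives 4388% and Tuesday's 132507%, so Thursday's has the smallest hold-up, and I chose it.

The weak link was the side step, which I had ignored. I took target to rise in a straight line after the lag and starting material to sit at its plateau, and integrating over the run on those terms gave the weight that goes to side product: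

side product 7.04%
target, reforged 35.0%

The forecast chose Thursday's, with 37% for Thursday's, 0.9% for Saturday's, <0.001% for Wednesday's and <0.001% for Tuesday's, holding that “the amount formed is limited by dissolution”. Its Thursday's figure stands higher than my 35.0%.

The simulation gave Thursday's as the leader, with 37.7% on Thursday's, 0.868% on Saturday's, 0% on Wednesday's and 0% on Tuesday's.

In Thursday's flask at 25.0 min, starting material and the two intermediates together stood at 17.5%, against my hold-up of 19.4%, and 38.2% of the charge was still solid, so that flask was still being fed when the run ended. The neighbouring flask repeats Thursday's at 70 °C. Its hold-up is 244% against 64.5% fed, so the same subtraction goes negative. That flask ended with 6.34% as intermediate B and 0.868% as target.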